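The target is a biflavone in which C-3 of the 5,7-dihydroxychromone (flavone 2) is bonded to C-3' of ring B of the 5-hydroxy-7-methoxyflavone (flavone 1). This hindered bond is never made by coupling: it is the CH2–aryl bond of 2-hydroxyphenylacetic acid. Flavone 1 is built para to the phenol, the arylacetate is C-aroylated, and the resulting benzyl-protected alpha-aryl beta-ketoester is condensed thermally with phloroglucinol (Mentzer annulation). That single operation forms C-4–C-4a and O-1–C-2 and closes ring C of flavone 2. It exploits the fact that ring A of flavone 2 is threefold-symmetric phloroglucinol and that C-3 is the alpha carbon of a 1,3-dicarbonyl unit.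

Key step: step 9

Step 1
Reactants: 1 2-hydroxyphenylacetic acid
Product: 2 2-(5-bromo-2-hydroxyphenyl)acetic acid
Conditions: Br2 (1.0 equiv), AcOH, 15 °C to rt
Reagents that add atoms: bromine, BrBr
Why: Electrophilic aromatic bromination of a phenol, in which the hydroxyl should direct the single equivalent of bromine to its free para position (C-5), the site that later carries flavone 1, while the side chain stays untouched.

Step 2
Reactants: 2 2-(5-bromo-2-hydroxyphenyl)acetic acid
Product: 3 benzyl 2-[2-(benzyloxy)-5-bromophenyl]acetate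
Conditions: BnBr (2.3 equiv), K2CO3 (3 equiv), DMF, 60 °C
Reagents that add atoms: benzyl bromide, BrCc1ccccc1
Why: Double SN2 benzylation (Williamson ether synthesis at the phenoxide and alkylation of the carboxylate) protects both acidic groups in one operation, the benzyl ester being only a spectator that step 5 cleaves.

Step 3
Reactants: 3 benzyl 2-[2-(benzyloxy)-5-bromophenyl]acetate
Product: 4 benzyl 2-[2-(benzyloxy)-5-formylphenyl]acetate
Conditions: CO/H2 (1:1, 5 bar), Pd(OAc)2 (cat.), di(1-adamantyl)-n-butylphosphine (cat.), TMEDA, toluene, 100 °C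
Reagents that add atoms: carbon monoxide, [C-]#[O+]
Why: Palladium-catalysed reductive carbonylation (formylation) of an aryl bromide by oxidative addition, CO insertion and hydrogenolysis of the acylpalladium species with TMEDA as HBr acceptor, a homogeneous process that should leave the benzyl ether and benzyl ester intact.

Step 4
Reactants: 5 2',6'-dihydroxy-4'-methoxyacetophenone
Product: 6 2'-(benzyloxy)-6'-hydroxy-4'-methoxyacetophenone
Conditions: BnBr (1.05 equiv), K2CO3 (1.2 equiv), acetone, reflux
Reagents that add atoms: benzyl bromide, BrCc1ccccc1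
Why: Williamson etherification that should stop at the mono-ether because the remaining hydroxyl is locked in a hydrogen bond to the ketone and is far less nucleophilic; the substrate is symmetric, so either hydroxyl gives the same product and the later 7-OMe position is unambiguous.

Step 5
Reactants: 4 benzyl 2-[2-(benzyloxy)-5-formylphenyl]acetate; 6 2'-(benzyloxy)-6'-hydroxy-4'-methoxyacetophenone
Product: 8 2-[2-(benzyloxy)-5-[(E)-3-(2-benzyloxy-6-hydroxy-4-methoxyphenyl)-3-oxoprop-1-enyl]phenyl]acetic acid (chalcone acid), via aldehyde acid 7 (not isolated)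
Conditions: KOH (2 equiv), EtOH/H2O, rt, 1 h (4 alone); then 6, KOH (50% aq, excess), rt, 36 h; aq HCl
Reagents that add atoms: potassium hydroxide, [K+].[OH-]
Why: Saponification first turns the arylacetate into an unreactive carboxylate, and the Claisen–Schmidt aldol condensation of the enolate of 6 with the non-enolisable aryl aldehyde, followed by E1cB loss of water, should then give the conjugated (E)-chalcone under thermodynamic control.

Step 6
Reactants: 8 chalcone acid
Product: 9 methyl 2-[2-(benzyloxy)-5-[(E)-3-(2-benzyloxy-6-hydroxy-4-methoxyphenyl)-3-oxoprop-1-enyl]phenyl]acetate (chalcone ester)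
Conditions: MeI (1.2 equiv), KHCO3 (1.5 equiv), DMF, rt
Reagents that add atoms: iodomethane, CI
Why: SN2 methylation of the carboxylate, in which hydrogencarbonate is too weak a base to ionise the chelated 2'-hydroxyl, so only the acid should be alkylated and the methyl ester needed for steps 8 and 9 is installed without acid.

Step 7
Reactants: 9 chalcone ester
Product: 11 methyl 2-[2-(benzyloxy)-5-(5-benzyloxy-7-methoxy-4-oxo-4H-chromen-2-yl)phenyl]acetate (flavone 1 ester), via flavanone 10 (not isolated)
Conditions: I2 (10 mol %), DMSO, 120 °C; aq Na2S2O3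
Reagents that add atoms: none
Why: Oxidative cyclisation of a 2'-hydroxychalcone, in which 6-endo-trig oxa-Michael addition of the free phenol gives flavanone 10 and the iodine/DMSO couple dehydrogenates it with DMSO as terminal oxidant, closing the pyranone ring of flavone 1 and placing the benzyloxy group at C-5.

Step 8
Reactants: 11 flavone 1 ester; 12 4-(benzyloxy)benzoyl chloride
Product: 13 methyl 3-[4-(benzyloxy)phenyl]-2-[2-(benzyloxy)-5-(5-benzyloxy-7-methoxy-4-oxo-4H-chromen-2-yl)phenyl]-3-oxopropanoate (racemic and largely enolised beta-ketoester)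
Conditions: LiN(SiMe3)2 (2.3 equiv), THF, -78 °C; then 12 (1.2 equiv), -78 to 0 °C; aq NH4Cl
Reagents that add atoms: none
Why: Crossed Claisen C-acylation, in which the arylacetate CH2 is by far the most acidic site of 11, its lithium enolate attacks the non-enolisable acid chloride at carbon, and the second equivalent of base stores the more acidic product as its enolate, which should prevent a second acylation.

Step 9
Reactants: 13 beta-ketoester; 14 phloroglucinol (anhydrous)
Product: 17 5-(benzyloxy)-2-[4-(benzyloxy)-3-[2-(4-benzyloxyphenyl)-5,7-dihydroxy-4-oxo-4H-chromen-3-yl]phenyl]-7-methoxy-4H-chromen-4-one (tri-O-benzyl biflavone), via aroylketene 15 (not isolated), via triketone 16 (not isolated)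
Conditions: 14 (4 equiv), neat melt (or Ph2O), 240 °C, Ar stream, no acid or base, 10–30 min (microwave or metal bath)
Reagents that add atoms: none
Why: On heating, the enolisable beta-ketoester 13 should expel methanol to give aroylketene 15, which acylates phloroglucinol at carbon through its keto tautomer (any O-aryl ester reverts to 15 and is funnelled the same way) to give triketone 16. An ortho hydroxyl of 16 then adds to the 4-benzyloxybenzoyl carbonyl in a 6-exo-trig closure and the hemiketal loses water, which closes the pyranone ring (ring C) of flavone 2 through the bonds C-4–C-4a and O-1–C-2 around the C-3–C-3' bond that is already in place. The closest known reaction type is the Mentzer pyrone synthesis, the uncatalysed thermal condensation of phloroglucinol with alpha-substituted beta-ketoesters to 3-substituted 5,7-dihydroxychromones. No stereocentre is created, since the racemic alpha carbon of 13 becomes sp2 C-3. The step needs the chromone and not the 4-arylcoumarin of the Pechmann mode, and one acylation per phloroglucinol: the absence of acid, the poor electrophilicity of the hindered diaryl ketone toward ring carbon and the excess of symmetric, unprotected phloroglucinol should secure both, and the threefold symmetry of ring A removes any regiochemical question. The short heating time and the gas stream that carries off methanol and water limit thermal loss of benzyl ethers and hydrolytic decarboxylation of 13.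

Step 10
Reactants: 17 tri-O-benzyl biflavone
Product: 18 5,7-dihydroxy-3-[2-hydroxy-5-(5-hydroxy-7-methoxy-4-oxo-4H-chromen-2-yl)phenyl]-2-(4-hydroxyphenyl)-4H-chromen-4-one (target, CNP0254254.0)
Conditions: H2 (1 atm), 10% Pd/C, THF/MeOH, rt
Reagents that add atoms: none
Why: Catalytic hydrogenolysis of the three aryl benzyl ethers under mild conditions that should leave the aryl methyl ether and the conjugated C-2/C-3 double bonds of both chromones untouched.

Compound list
1 | 2-hydroxyphenylacetic acid | OC(=O)Cc1ccccc1O | starting material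
2 | 2-(5-bromo-2-hydroxyphenyl)acetic acid | OC(=O)Cc1cc(Br)ccc1O | intermediate
3 | benzyl 2-[2-(benzyloxy)-5-bromophenyl]acetate | O=C(Cc1cc(Br)ccc1OCc1ccccc1)OCc1ccccc1 | intermediate
4 | benzyl 2-[2-(benzyloxy)-5-formylphenyl]acetate | O=C(Cc1cc(C=O)ccc1OCc1ccccc1)OCc1ccccc1 | intermediate
5 | 2',6'-dihydroxy-4'-methoxyacetophenone | CC(=O)c1c(O)cc(OC)cc1O | starting material
6 | 2'-(benzyloxy)-6'-hydroxy-4'-methoxyacetophenone | CC(=O)c1c(O)cc(OC)cc1OCc1ccccc1 | intermediate
7 | 2-[2-(benzyloxy)-5-formylphenyl]acetic acid (present as its potassium salt, not isolated) | OC(=O)Cc1cc(C=O)ccc1OCc1ccccc1 | intermediate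
8 | 2-[2-(benzyloxy)-5-[(E)-3-(2-benzyloxy-6-hydroxy-4-methoxyphenyl)-3-oxoprop-1-enyl]phenyl]acetic acid | OC(=O)Cc1cc(/C=C/C(=O)c2c(O)cc(OC)cc2OCc2ccccc2)ccc1OCc1ccccc1 | intermediate
9 | methyl 2-[2-(benzyloxy)-5-[(E)-3-(2-benzyloxy-6-hydroxy-4-methoxyphenyl)-3-oxoprop-1-enyl]phenyl]acetate | COC(=O)Cc1cc(/C=C/C(=O)c2c(O)cc(OC)cc2OCc2ccccc2)ccc1OCc1ccccc1 | intermediate
10 | methyl 2-[2-(benzyloxy)-5-(5-benzyloxy-7-methoxy-4-oxochroman-2-yl)phenyl]acetate (racemic flavanone, not isolated) | COC(=O)Cc1cc(C2CC(=O)c3c(OCc4ccccc4)cc(OC)cc3O2)ccc1OCc1ccccc1 | intermediate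
11 | methyl 2-[2-(benzyloxy)-5-(5-benzyloxy-7-methoxy-4-oxo-4H-chromen-2-yl)phenyl]acetate | COC(=O)Cc1cc(-c2cc(=O)c3c(OCc4ccccc4)cc(OC)cc3o2)ccc1OCc1ccccc1 | intermediate
12 | 4-(benzyloxy)benzoyl chloride | O=C(Cl)c1ccc(OCc2ccccc2)cc1 | starting material
13 | methyl 3-[4-(benzyloxy)phenyl]-2-[2-(benzyloxy)-5-(5-benzyloxy-7-methoxy-4-oxo-4H-chromen-2-yl)phenyl]-3-oxopropanoate (racemic, enolisable) | COC(=O)C(C(=O)c1ccc(OCc2ccccc2)cc1)c1cc(-c2cc(=O)c3c(OCc4ccccc4)cc(OC)cc3o2)ccc1OCc1ccccc1 | intermediate
14 | phloroglucinol (benzene-1,3,5-triol) | Oc1cc(O)cc(O)c1 | starting material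
15 | 2-[2-(benzyloxy)-5-(5-benzyloxy-7-methoxy-4-oxo-4H-chromen-2-yl)phenyl]-3-[4-(benzyloxy)phenyl]prop-1-ene-1,3-dione (aroylketene, not isolated) | O=C=C(C(=O)c1ccc(OCc2ccccc2)cc1)c1cc(-c2cc(=O)c3c(OCc4ccccc4)cc(OC)cc3o2)ccc1OCc1ccccc1 | intermediate
16 | 2-[2-(benzyloxy)-5-(5-benzyloxy-7-methoxy-4-oxo-4H-chromen-2-yl)phenyl]-1-[4-(benzyloxy)phenyl]-3-(2,4,6-trihydroxyphenyl)propane-1,3-dione (not isolated) | O=C(c1c(O)cc(O)cc1O)C(C(=O)c1ccc(OCc2ccccc2)cc1)c1cc(-c2cc(=O)c3c(OCc4ccccc4)cc(OC)cc3o2)ccc1OCc1ccccc1 | intermediate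
17 | 5-(benzyloxy)-2-[4-(benzyloxy)-3-[2-(4-benzyloxyphenyl)-5,7-dihydroxy-4-oxo-4H-chromen-3-yl]phenyl]-7-methoxy-4H-chromen-4-one | COc1cc(OCc6ccccc6)c2c(=O)cc(-c3ccc(OCc7ccccc7)c(-c4c(-c5ccc(OCc8ccccc8)cc5)oc5cc(O)cc(O)c5c4=O)c3)oc2c1 | intermediate
18 | 5,7-dihydroxy-3-[2-hydroxy-5-(5-hydroxy-7-methoxy-4-oxo-4H-chromen-2-yl)phenyl]-2-(4-hydroxyphenyl)-4H-chromen-4-one (CNP0254254.0) | COc1cc(O)c2c(=O)cc(-c3ccc(O)c(-c4c(-c5ccc(O)cc5)oc5cc(O)cc(O)c5c4=O)c3)oc2c1 | target

Total step count: 10 steps.
Longest linear sequence: 9 steps (1 → 2 → 3 → 4 → 8 → 9 → 11 → 13 → 17 → 18; step 4 is the one-step side branch).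

Steps most likely to fail

1. Step 9 (thermal annulation). At 240 °C the benzyl ethers may migrate or be lost. The ketoester may also be hydrolysed and decarboxylated by the water that is released before the hindered ketene is captured, or ring closure may take the Pechmann course. The fallback sets out from 6 and comes back to the route at 18; it gives up the annulation and makes the C-3–C-3' bond by Suzuki–Miyaura coupling. Acetophenone 6 and bought 4-(benzyloxy)-3-bromobenzaldehyde are condensed (KOH, EtOH/H2O, rt) to bromochalcone F1, which I2 (cat.) in DMSO at 120 °C should convert into 3'-bromoflavone F2. Miyaura borylation (B2pin2, PdCl2(dppf), KOAc, dioxane, 90 °C) then gives pinacol boronate F3. Separately, bought apigenin is benzylated at all three hydroxyls (BnBr, K2CO3, DMF, 80 °C) to tri-O-benzylapigenin F4, which is lithiated and iodinated at C-3 (LDA, THF, -78 °C, then I2) to 3-iodoflavone F5. Coupling of F3 with F5 (Pd(OAc)2, SPhos, K3PO4, toluene/H2O, 100 °C) should give penta-O-benzyl biflavone F6, and hydrogenolysis (H2, 10% Pd/C, THF/MeOH) of its five benzyl ethers returns to 18.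

2. Step 8 (C-aroylation). O-acylation of the ester enolate or of the product enolate may compete, or the silylamide base may consume the acid chloride, so that conversion of 11 stalls. The fallback sets out from 11 and comes back at 13; it replaces the acylation by aldol addition and oxidation. The lithium enolate of 11 (LiN(SiMe3)2, 1.1 equiv, THF, -78 °C) is added to bought 4-(benzyloxy)benzaldehyde and quenched cold to give beta-hydroxy ester F7 as a mixture of diastereomers, both centres being erased later. Oxidation with Dess–Martin periodinane (CH2Cl2, NaHCO3, rt) should then give 13.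

3. Step 3 (formylation). The arylpalladium intermediate may be reduced before CO insertion (hydrodebromination), or the catalyst may be deactivated under CO/H2. The fallback sets out from 3 and comes back at 4; it introduces the aldehyde carbon as a vinyl group. Stille coupling of 3 with tributyl(vinyl)stannane (Pd(PPh3)4, toluene, 100 °C, no base) gives styrene F8, and Lemieux–Johnson cleavage (OsO4 cat., NaIO4, 2,6-lutidine, dioxane/H2O, rt) should deliver 4.

Further compounds
F1 | step 9 | (E)-1-[2-(benzyloxy)-6-hydroxy-4-methoxyphenyl]-3-[4-(benzyloxy)-3-bromophenyl]prop-2-en-1-one | COc1cc(O)c(C(=O)/C=C/c2ccc(OCc3ccccc3)c(Br)c2)c(OCc2ccccc2)c1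
F2 | step 9 | 5-(benzyloxy)-2-[4-(benzyloxy)-3-bromophenyl]-7-methoxy-4H-chromen-4-one | COc1cc(OCc2ccccc2)c2c(=O)cc(-c3ccc(OCc4ccccc4)c(Br)c3)oc2c1
F3 | step 9 | 5-(benzyloxy)-2-[4-(benzyloxy)-3-(4,4,5,5-tetramethyl-1,3,2-dioxaborolan-2-yl)phenyl]-7-methoxy-4H-chromen-4-one | COc1cc(OCc2ccccc2)c2c(=O)cc(-c3ccc(OCc4ccccc4)c(B5OC(C)(C)C(C)(C)O5)c3)oc2c1
F4 | step 9 | 5,7-bis(benzyloxy)-2-[4-(benzyloxy)phenyl]-4H-chromen-4-one | O=c1cc(-c2ccc(OCc3ccccc3)cc2)oc2cc(OCc3ccccc3)cc(OCc3ccccc3)c12
F5 | step 9 | 5,7-bis(benzyloxy)-2-[4-(benzyloxy)phenyl]-3-iodo-4H-chromen-4-one | O=c1c(I)c(-c2ccc(OCc3ccccc3)cc2)oc2cc(OCc3ccccc3)cc(OCc3ccccc3)c12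
F6 | step 9 | 5,7-bis(benzyloxy)-3-[2-(benzyloxy)-5-(5-benzyloxy-7-methoxy-4-oxo-4H-chromen-2-yl)phenyl]-2-[4-(benzyloxy)phenyl]-4H-chromen-4-one | COc1cc(OCc2ccccc2)c2c(=O)cc(-c3ccc(OCc4ccccc4)c(-c4c(-c5ccc(OCc6ccccc6)cc5)oc5cc(OCc6ccccc6)cc(OCc6ccccc6)c5c4=O)c3)oc2c1
F7 | step 8 | methyl 3-[4-(benzyloxy)phenyl]-2-[2-(benzyloxy)-5-(5-benzyloxy-7-methoxy-4-oxo-4H-chromen-2-yl)phenyl]-3-hydroxypropanoate (mixture of diastereomers, each racemic) | COC(=O)C(C(O)c1ccc(OCc2ccccc2)cc1)c1cc(-c2cc(=O)c3c(OCc4ccccc4)cc(OC)cc3o2)ccc1OCc1ccccc1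
F8 | step 3 | benzyl 2-[2-(benzyloxy)-5-vinylphenyl]acetate | C=Cc1ccc(OCc2ccccc2)c(CC(=O)OCc2ccccc2)c1
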